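**Retrosynthetic overview**

1. The strategy rests on the isoquinoline benzo ring, which carries oxygen at C6 and C8 and its only carbon substituent at C7 between them. C5–C6 and C7–C8 are therefore cut back to the 4-methyl group and the ester of methyl 4,6-dimethylnicotinate and to an isochroman-3-ylacetic N-methoxy-N-methylamide (Claisen acylation, then Dieckmann closure).
2. The bridging acetal bond (isochroman C1 to the C6 oxygen, closing the 2,8-dioxabicyclo[3.3.1]nonane) is made afterwards by acid from the 1-methoxyisochroman. The acetyl group is unmasked last from a vinyl group.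
3. The isochroman with C3 and C4 comes from an anti homoallylic alcohol, made by chiral phosphoric acid-catalysed allylboration of 3-oxopropyl benzoate with a ring A (E)-cinnamyl pinacolboronate, followed by acetal closure.
4. Ring A comes from 4-bromo-2,6-dimethoxybenzaldehyde by mono-demethylation, reduction, silylation, lithiation/formylation between Br and OMe, vinylation and cross-metathesis.
5. Ring order: ring A (purchased) → isochroman pyran ring (step 11) → isoquinoline benzo ring (step 15) → bridging 1,3-dioxane ring (step 20).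

Key step: step 15

**Remarks and assumptions**

- Abbreviations: TIPS = triisopropylsilyl; Ar = 2-(dimethoxymethyl)-3-methoxy-5-(triisopropylsilyloxy)-4-[(triisopropylsilyloxy)methyl]phenyl; Iso = 4-ethenyl-1,8-dimethoxy-6-(triisopropylsilyloxy)-7-[(triisopropylsilyloxy)methyl]-3,4-dihydro-1H-isochromen-3-yl, with H3 and H4 cis and the 1-OMe group trans to the C3 substituent; (R)-TRIP = (R)-3,3'-bis(2,4,6-triisopropylphenyl)-1,1'-binaphthyl-2,2'-diyl hydrogen phosphate.
- Both phenols of 22 are ortho to C7 and either could close onto the acetal carbon. The C6 hydroxyl is therefore marked by a sterically selective silylation (step 16) and the C8 hydroxyl is methylated (step 17) before the bridge is closed; 22 and 23 are kept away from acid.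
- C1 of the methoxyisochromans 15–26 is drawn as the anomer expected to prevail (OMe pseudoaxial, trans to the C3 substituent). Its epimer would be carried along, because C1 is formed anew in step 20.
- Ring A is carried as aryl and benzyl TIPS ethers, because the bulky, non-coordinating aryl silyl ether is what steers the lithiation of step 4 to the carbon next to the methoxy group.
- The sense of induction in step 10 is assigned by analogy with simple allyl- and crotylboronates; should it prove opposite, the (S)-acid would be used.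
- 1, 10 and 20 are taken as purchased.

**Route**

Step 1
Reactants: 1 4-bromo-2,6-dimethoxybenzaldehyde
Product: 2 4-bromo-2-hydroxy-6-methoxybenzaldehyde
Conditions: BCl3 (1.2 equiv), CH2Cl2, −78 → 0 °C; H2O
Reagents that add atoms: none
Why: Chelation-controlled mono-demethylation: boron bound to the aldehyde oxygen cleaves one of the two equivalent ortho methyl ethers, and the resulting boron chelate shields the second.

Step 2
Reactants: 2 4-bromo-2-hydroxy-6-methoxybenzaldehyde
Product: 3 5-bromo-2-(hydroxymethyl)-3-methoxyphenol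
Conditions: NaBH4, MeOH, 0 °C
Reagents that add atoms: none
Why: Borohydride reduction of the aldehyde gives the salicyl alcohol and leaves the aryl bromide untouched.

Step 3
Reactants: 3 5-bromo-2-(hydroxymethyl)-3-methoxyphenol
Product: 4 5-bromo-1-methoxy-3-(triisopropylsilyloxy)-2-[(triisopropylsilyloxy)methyl]benzene
Conditions: TIPSOTf (2.5 equiv), 2,6-lutidine, CH2Cl2, 0 °C
Reagents that add atoms: triisopropylsilyl trifluoromethanesulfonate, CC(C)[Si](C(C)C)(C(C)C)OS(=O)(=O)C(F)(F)F
Why: The silyl triflate silylates phenol and benzylic alcohol alike, and the bulky aryl silyl ether neither binds lithium nor leaves room beside it, which step 4 exploits.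

Step 4
Reactants: 4 5-bromo-1-methoxy-3-(triisopropylsilyloxy)-2-[(triisopropylsilyloxy)methyl]benzene
Product: 6 2-bromo-6-methoxy-4-(triisopropylsilyloxy)-5-[(triisopropylsilyloxy)methyl]benzaldehyde, via aryllithium 5 (not isolated)
Conditions: LiN(i-Pr)2 (1.2 equiv), THF, −78 °C; DMF, −78 → −40 °C; aq NH4Cl
Reagents that add atoms: N,N-dimethylformamide, CN(C)C=O
Why: Directed ortho-metalation with a lithium amide, which does not exchange bromine, removes the ring proton flanked by bromine and the lithium-coordinating methoxy group rather than the one shielded by the silyloxy group, and the aryllithium is formylated by DMF.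

Step 5
Reactants: 6 2-bromo-6-methoxy-4-(triisopropylsilyloxy)-5-[(triisopropylsilyloxy)methyl]benzaldehyde
Product: 7 1-bromo-2-(dimethoxymethyl)-3-methoxy-5-(triisopropylsilyloxy)-4-[(triisopropylsilyloxy)methyl]benzene
Conditions: HC(OMe)3, PPTS (cat.), MeOH, rt
Reagents that add atoms: trimethyl orthoformate, COC(OC)OC
Why: Acid-catalysed acetalisation driven by the orthoformate masks the aldehyde, which would otherwise react with the allylboronate built next.

Step 6
Reactants: 7 1-bromo-2-(dimethoxymethyl)-3-methoxy-5-(triisopropylsilyloxy)-4-[(triisopropylsilyloxy)methyl]benzene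
Product: 8 2-(dimethoxymethyl)-1-ethenyl-3-methoxy-5-(triisopropylsilyloxy)-4-[(triisopropylsilyloxy)methyl]benzene
Conditions: tributyl(vinyl)stannane, Pd(PPh3)4 (5 mol%), toluene, 100 °C
Reagents that add atoms: tributyl(vinyl)stannane, C=C[Sn](CCCC)(CCCC)CCCC
Why: Stille coupling replaces bromine by vinyl under neutral conditions that spare the aryl silyl ether and the acetal.

Step 7
Reactants: 8 2-(dimethoxymethyl)-1-ethenyl-3-methoxy-5-(triisopropylsilyloxy)-4-[(triisopropylsilyloxy)methyl]benzene
Product: 9 2-[(E)-3-Ar-prop-2-en-1-yl]-4,4,5,5-tetramethyl-1,3,2-dioxaborolane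
Conditions: allyl pinacolboronate (3 equiv), second-generation Grubbs catalyst (H2IMes)(PCy3)Cl2Ru=CHPh (5 mol%), CH2Cl2, 40 °C
Reagents that add atoms: 2-allyl-4,4,5,5-tetramethyl-1,3,2-dioxaborolane, C=CCB1OC(C)(C)C(C)(C)O1
Why: Olefin cross-metathesis between a styrene and an allylboronate gives the conjugated E alkene under thermodynamic control, with loss of ethylene.

Step 8
Reactants: 10 propane-1,3-diol
Product: 11 3-hydroxypropyl benzoate
Conditions: BzCl (1 equiv), diol (3 equiv), Et3N, CH2Cl2, 0 °C
Reagents that add atoms: benzoyl chloride, O=C(Cl)c1ccccc1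
Why: Acylation with the diol in excess gives the mono-ester, and the benzoate is chosen because it can later be removed without acid or fluoride.

Step 9
Reactants: 11 3-hydroxypropyl benzoate
Product: 12 3-oxopropyl benzoate
Conditions: Dess–Martin periodinane, CH2Cl2, rt; used fresh
Reagents that add atoms: none
Why: Periodinane oxidation stops at the aldehyde and, being free of base, does not provoke loss of benzoate from the beta-acyloxy aldehyde.

Step 10
Reactants: 9 2-[(E)-3-Ar-prop-2-en-1-yl]-4,4,5,5-tetramethyl-1,3,2-dioxaborolane; 12 3-oxopropyl benzoate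
Product: 14 (3S,4S)-4-Ar-3-hydroxyhex-5-en-1-yl benzoate, via borate ester 13 (not isolated)
Conditions: (R)-TRIP (10 mol%), 4 Å MS, toluene, −30 → 0 °C; aq NaHCO3
Reagents that add atoms: none
Why: Chiral phosphoric acid-catalysed allylboration through a closed chair transition state, in which the E geometry of the boronate places aryl and aldehyde chain equatorial and so sets the anti relation of C3 and C4, while the (R)-configured acid, hydrogen-bonded to a boronate oxygen and the formyl hydrogen, is expected to expose the Re face of the aldehyde and set 3S.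

Step 11
Reactants: 14 (3S,4S)-4-Ar-3-hydroxyhex-5-en-1-yl benzoate
Product: 15 2-[(1R,3S,4S)-Iso]ethyl benzoate
Conditions: PPTS (10 mol%), 5 Å MS, CH2Cl2, rt
Reagents that add atoms: none
Why: Intramolecular transacetalisation in which the secondary hydroxyl captures the oxocarbenium ion from the dimethyl acetal in a 6-exo closure, equilibration placing the C1 methoxy group pseudoaxial (anomeric effect) while C3 and C4 are untouched.

Step 12
Reactants: 15 2-[(1R,3S,4S)-Iso]ethyl benzoate
Product: 16 2-[(1R,3S,4S)-Iso]ethanol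
Conditions: i-Bu2AlH (2.5 equiv), CH2Cl2, −78 °C; Rochelle salt
Reagents that add atoms: none
Why: Reductive ester cleavage frees the primary hydroxyl under acid-free conditions, so that it cannot displace the C1 methoxy group to form a bridged acetal, and leaves the aryl silyl ethers in place.

Step 13
Reactants: 16 2-[(1R,3S,4S)-Iso]ethanol
Product: 18 [(1R,3S,4S)-Iso]acetic acid, via aldehyde 17 (not isolated)
Conditions: TEMPO (10 mol%), NaClO2 (2 equiv), NaOCl (2 mol%), MeCN/phosphate buffer pH 6.7, 35 °C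
Reagents that add atoms: sodium chlorite, [Na+].[O-]Cl=O
Why: Oxoammonium-catalysed oxidation with chlorite as terminal oxidant takes the primary alcohol through the aldehyde to the acid near neutral pH, which the methyl acetal, the alkene and the silyl ethers tolerate.

Step 14
Reactants: 18 [(1R,3S,4S)-Iso]acetic acid
Product: 19 2-[(1R,3S,4S)-Iso]-N-methoxy-N-methylacetamide
Conditions: MeNHOMe·HCl, EDC·HCl, HOBt, i-Pr2NEt, CH2Cl2, 0 °C → rt (acid used at once)
Reagents that add atoms: N,O-dimethylhydroxylamine hydrochloride, CNOC.Cl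
Why: Carbodiimide coupling gives the N-methoxy-N-methylamide under mildly basic conditions, the acid being coupled at once so that it cannot lactonise onto the acetal carbon.

Step 15
Reactants: 19 2-[(1R,3S,4S)-Iso]-N-methoxy-N-methylacetamide; 20 methyl 4,6-dimethylnicotinate
Product: 22 7-[(1R,3R,4S)-Iso]-3-methylisoquinoline-6,8-diol, via keto ester 21 (not isolated)
Conditions: 20 (2.2 equiv), LiN(i-Pr)2 (2.1 equiv), THF, −78 °C; 19, −78 → −20 °C; LiN(i-Pr)2 (2 equiv), −78 → 0 °C; cold aq NH4Cl; crude product kept off acidic silica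
Reagents that add atoms: none
Why: LiN(i-Pr)2 removes a proton from the 4-methyl group of 20, which lies next to the ester (lithium held by the carbonyl oxygen) and para to the ring nitrogen, and the resulting lateral anion acylates on the N-methoxy-N-methylamide of 19; on warming the chelated adduct collapses to the aryl-acetonyl ketone 21, present as its conjugated enolate, and this forms C5–C6. A second charge of amide base gives the 1,3-dianion, whose outer carbon (the CH2 attached to isochroman C3) attacks the neighbouring ester in a 6-exo-trig Dieckmann closure that forms C7–C8, and loss of methoxide with enolisation delivers the aromatic 6,8-diol. The closest known reaction type is the lateral lithiation–acylation–Dieckmann benzannulation of ortho-toluates to naphthalene-1,3-diols, here transferred to a 4-methylnicotinate. No stereocentre is created, and C3 and C4 are preserved as long as the beta-alkoxy enolate does not expel the ring oxygen, which lithium counter-ions and temperatures at or below 0 °C are meant to ensure. Site selectivity is needed twice: the 4-methyl group must be deprotonated in preference to the 6-methyl group, which the adjacent ester secures, and only the enolate carbon on the isochroman side can reach the ester through a six-membered transition state. Silyl ethers, methyl acetal and vinyl group are inert to the amide base, and the amide is added to preformed anion so that no free LiN(i-Pr)2 can enolise it.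

Step 16
Reactants: 22 7-[(1R,3R,4S)-Iso]-3-methylisoquinoline-6,8-diol
Product: 23 7-[(1R,3R,4S)-Iso]-3-methyl-6-(triisopropylsilyloxy)isoquinolin-8-ol
Conditions: TIPSCl (1.1 equiv), imidazole, DMF, 0 °C
Reagents that add atoms: chlorotriisopropylsilane, CC(C)[Si](Cl)(C(C)C)C(C)C
Why: Silylation of phenols is governed by steric access, and since C6–OH has a ring hydrogen on its open side whereas C8–OH is wedged between the C7 substituent and the peri C1–H, one equivalent of the bulky chlorosilane under basic, acetal-safe conditions should mark C6–OH.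

Step 17
Reactants: 23 7-[(1R,3R,4S)-Iso]-3-methyl-6-(triisopropylsilyloxy)isoquinolin-8-ol
Product: 24 7-[(1R,3R,4S)-Iso]-8-methoxy-3-methyl-6-(triisopropylsilyloxy)isoquinoline
Conditions: MeOH, PPh3, DIAD, THF, 0 °C → rt
Reagents that add atoms: methanol, CO
Why: Mitsunobu etherification alkylates the remaining acidic phenol on oxygen under neutral conditions, so that the ring nitrogen is not quaternised, no silyl ether is cleaved and the acetal is not ionised.

Step 18
Reactants: 24 7-[(1R,3R,4S)-Iso]-8-methoxy-3-methyl-6-(triisopropylsilyloxy)isoquinoline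
Product: 25 7-[(1R,3R,4S)-4-ethenyl-6-hydroxy-7-(hydroxymethyl)-1,8-dimethoxyisochroman-3-yl]-8-methoxy-3-methylisoquinolin-6-ol
Conditions: Bu4NF (5 equiv), THF, 0 °C → rt; aq NH4Cl
Reagents that add atoms: none
Why: Fluoride cleaves the two aryl silyl ethers and the benzylic silyl ether in one operation without affecting the acetal or the alkene.

Step 19
Reactants: 25 7-[(1R,3R,4S)-4-ethenyl-6-hydroxy-7-(hydroxymethyl)-1,8-dimethoxyisochroman-3-yl]-8-methoxy-3-methylisoquinolin-6-ol
Product: 26 (1R,3R,4S)-4-ethenyl-6-hydroxy-3-(6-hydroxy-8-methoxy-3-methylisoquinolin-7-yl)-1,8-dimethoxyisochroman-7-carbaldehyde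
Conditions: MnO2 (excess), CH2Cl2, rt
Reagents that add atoms: none
Why: Manganese dioxide oxidises only the benzylic (ortho-hydroxybenzyl) alcohol, giving the hydrogen-bonded salicylaldehyde.

Step 20
Reactants: 26 (1R,3R,4S)-4-ethenyl-6-hydroxy-3-(6-hydroxy-8-methoxy-3-methylisoquinolin-7-yl)-1,8-dimethoxyisochroman-7-carbaldehyde
Product: 27 bridged acetal with vinyl at C4 (4-ethenyl analogue of the target)
Conditions: CSA (1.5 equiv), 4 Å MS, CH2Cl2, 0 °C → rt; aq NaHCO3
Reagents that add atoms: none
Why: Acid ionises the methyl acetal to an oxocarbenium ion stabilised by ring A, and the only phenol within reach, C6–OH, captures it in a six-membered transacetalisation in which the tether allows attack only on the face cis to the C3–aryl bond, which sets C1.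

Step 21
Reactants: 27 bridged acetal with vinyl at C4
Product: 28 target CNP0584953.1
Conditions: PdCl2 (0.3 equiv), CuCl (1 equiv), O2 (1 atm), DMF/H2O 7:1, rt
Reagents that add atoms: water, O
Why: Tsuji–Wacker oxidation (Markovnikov hydroxypalladation of the terminal alkene, then beta-hydride elimination) gives the methyl ketone without breaking a bond at C4, and as the last step it exposes the now enolisable C4 to no further acid or base.

**Compound list**

1 | 4-bromo-2,6-dimethoxybenzaldehyde | COc1cc(Br)cc(OC)c1C=O | starting material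
2 | 4-bromo-2-hydroxy-6-methoxybenzaldehyde | COc1cc(Br)cc(O)c1C=O | intermediate
3 | 5-bromo-2-(hydroxymethyl)-3-methoxyphenol | COc1cc(Br)cc(O)c1CO | intermediate
4 | 5-bromo-1-methoxy-3-(triisopropylsilyloxy)-2-[(triisopropylsilyloxy)methyl]benzene | COc1cc(Br)cc(O[Si](C(C)C)(C(C)C)C(C)C)c1CO[Si](C(C)C)(C(C)C)C(C)C | intermediate
5 | 6-lithio derivative of 4 (lithium on the ring carbon between OMe and Br) | COc1c([Li])c(Br)cc(O[Si](C(C)C)(C(C)C)C(C)C)c1CO[Si](C(C)C)(C(C)C)C(C)C | intermediate
6 | 2-bromo-6-methoxy-4-(triisopropylsilyloxy)-5-[(triisopropylsilyloxy)methyl]benzaldehyde | COc1c(C=O)c(Br)cc(O[Si](C(C)C)(C(C)C)C(C)C)c1CO[Si](C(C)C)(C(C)C)C(C)C | intermediate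
7 | 1-bromo-2-(dimethoxymethyl)-3-methoxy-5-(triisopropylsilyloxy)-4-[(triisopropylsilyloxy)methyl]benzene | COc1c(C(OC)OC)c(Br)cc(O[Si](C(C)C)(C(C)C)C(C)C)c1CO[Si](C(C)C)(C(C)C)C(C)C | intermediate
8 | 2-(dimethoxymethyl)-1-ethenyl-3-methoxy-5-(triisopropylsilyloxy)-4-[(triisopropylsilyloxy)methyl]benzene | COc1c(C(OC)OC)c(C=C)cc(O[Si](C(C)C)(C(C)C)C(C)C)c1CO[Si](C(C)C)(C(C)C)C(C)C | intermediate
9 | 2-[(E)-3-Ar-prop-2-en-1-yl]-4,4,5,5-tetramethyl-1,3,2-dioxaborolane | COc1c(C(OC)OC)c(/C=C/CB2OC(C)(C)C(C)(C)O2)cc(O[Si](C(C)C)(C(C)C)C(C)C)c1CO[Si](C(C)C)(C(C)C)C(C)C | intermediate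
10 | propane-1,3-diol | OCCCO | starting material
11 | 3-hydroxypropyl benzoate | OCCCOC(=O)c1ccccc1 | intermediate
12 | 3-oxopropyl benzoate | O=CCCOC(=O)c1ccccc1 | intermediate
13 | pinacol borate ester of 14 (O–B bond at the C3 oxygen) | O=C(OCC[C@H](OB1OC(C)(C)C(C)(C)O1)[C@@H](C=C)c1cc(O[Si](C(C)C)(C(C)C)C(C)C)c(CO[Si](C(C)C)(C(C)C)C(C)C)c(OC)c1C(OC)OC)c1ccccc1 | intermediate
14 | (3S,4S)-4-Ar-3-hydroxyhex-5-en-1-yl benzoate (anti) | O=C(OCC[C@H](O)[C@@H](C=C)c1cc(O[Si](C(C)C)(C(C)C)C(C)C)c(CO[Si](C(C)C)(C(C)C)C(C)C)c(OC)c1C(OC)OC)c1ccccc1 | intermediate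
15 | 2-[(1R,3S,4S)-Iso]ethyl benzoate | COc1c(CO[Si](C(C)C)(C(C)C)C(C)C)c(O[Si](C(C)C)(C(C)C)C(C)C)cc2c1[C@H](OC)O[C@@H](CCOC(=O)c1ccccc1)[C@H]2C=C | intermediate
16 | 2-[(1R,3S,4S)-Iso]ethanol | COc1c(CO[Si](C(C)C)(C(C)C)C(C)C)c(O[Si](C(C)C)(C(C)C)C(C)C)cc2c1[C@H](OC)O[C@@H](CCO)[C@H]2C=C | intermediate
17 | [(1R,3S,4S)-Iso]acetaldehyde | COc1c(CO[Si](C(C)C)(C(C)C)C(C)C)c(O[Si](C(C)C)(C(C)C)C(C)C)cc2c1[C@H](OC)O[C@@H](CC=O)[C@H]2C=C | intermediate
18 | [(1R,3S,4S)-Iso]acetic acid | COc1c(CO[Si](C(C)C)(C(C)C)C(C)C)c(O[Si](C(C)C)(C(C)C)C(C)C)cc2c1[C@H](OC)O[C@@H](CC(=O)O)[C@H]2C=C | intermediate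
19 | 2-[(1R,3S,4S)-Iso]-N-methoxy-N-methylacetamide | COc1c(CO[Si](C(C)C)(C(C)C)C(C)C)c(O[Si](C(C)C)(C(C)C)C(C)C)cc2c1[C@H](OC)O[C@@H](CC(=O)N(C)OC)[C@H]2C=C | intermediate
20 | methyl 4,6-dimethylnicotinate | COC(=O)c1cnc(C)cc1C | starting material
21 | methyl 6-methyl-4-{2-oxo-3-[(1R,3S,4S)-Iso]propyl}pyridine-3-carboxylate | COc1c(CO[Si](C(C)C)(C(C)C)C(C)C)c(O[Si](C(C)C)(C(C)C)C(C)C)cc2c1[C@H](OC)O[C@@H](CC(=O)Cc1cc(C)ncc1C(=O)OC)[C@H]2C=C | intermediate
22 | 7-[(1R,3R,4S)-Iso]-3-methylisoquinoline-6,8-diol | COc1c(CO[Si](C(C)C)(C(C)C)C(C)C)c(O[Si](C(C)C)(C(C)C)C(C)C)cc2c1[C@H](OC)O[C@@H](c1c(O)cc3cc(C)ncc3c1O)[C@H]2C=C | intermediate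
23 | 7-[(1R,3R,4S)-Iso]-3-methyl-6-(triisopropylsilyloxy)isoquinolin-8-ol | COc1c(CO[Si](C(C)C)(C(C)C)C(C)C)c(O[Si](C(C)C)(C(C)C)C(C)C)cc2c1[C@H](OC)O[C@@H](c1c(O[Si](C(C)C)(C(C)C)C(C)C)cc3cc(C)ncc3c1O)[C@H]2C=C | intermediate
24 | 7-[(1R,3R,4S)-Iso]-8-methoxy-3-methyl-6-(triisopropylsilyloxy)isoquinoline | COc1c(CO[Si](C(C)C)(C(C)C)C(C)C)c(O[Si](C(C)C)(C(C)C)C(C)C)cc2c1[C@H](OC)O[C@@H](c1c(O[Si](C(C)C)(C(C)C)C(C)C)cc3cc(C)ncc3c1OC)[C@H]2C=C | intermediate
25 | 7-[(1R,3R,4S)-4-ethenyl-6-hydroxy-7-(hydroxymethyl)-1,8-dimethoxyisochroman-3-yl]-8-methoxy-3-methylisoquinolin-6-ol | COc1c(CO)c(O)cc2c1[C@H](OC)O[C@@H](c1c(O)cc3cc(C)ncc3c1OC)[C@H]2C=C | intermediate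
26 | (1R,3R,4S)-4-ethenyl-6-hydroxy-3-(6-hydroxy-8-methoxy-3-methylisoquinolin-7-yl)-1,8-dimethoxyisochroman-7-carbaldehyde | COc1c(C=O)c(O)cc2c1[C@H](OC)O[C@@H](c1c(O)cc3cc(C)ncc3c1OC)[C@H]2C=C | intermediate
27 | bridged acetal, 4-ethenyl analogue of the target: isochroman C1 bonded to the isoquinoline C6 oxygen and C3 to isoquinoline C7; isochroman H1, H3 and H4 on one face, the O–aryl bridge on the other; ring A with 8-OMe, 7-CHO, 6-OH | COc1c(C=O)c(O)cc2c1[C@H]1Oc3cc4cc(C)ncc4c(OC)c3[C@H](O1)[C@H]2C=C | intermediate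
28 | CNP0584953.1: as 27 with acetyl in place of vinyl at C4, acetyl cis to the C3–aryl bond | COc1c(C=O)c(O)cc2c1[C@H]1Oc3cc4cc(C)ncc4c(OC)c3[C@H](O1)[C@H]2C(C)=O | target

**Step count and risks**

Total step count: 21. Longest linear sequence: 19 steps (1 → 28 through steps 1–7 and 10–21); steps 8 and 9 form the two-step aldehyde branch.

Steps most likely to fail:

Step 15 (key step). The ketone enolate or dianion may expel the ring oxygen at C3 (retro-oxa-Michael ring opening, eased because that oxygen is an acetal oxygen). The lateral anion may also condense with unreacted ester 20, or deprotonation may take place at the 6-methyl group. Fallback: the beta-oxygen is carried through the annulation as a lithium alkoxide, which cannot act as a leaving group. Setting out from 14, i-Bu2AlH (CH2Cl2, −78 °C) removes the benzoate without closing the ring and should give (3S,4S)-4-Ar-hex-5-ene-1,3-diol F1. TEMPO/NaClO2 at pH 6.7 should oxidise only the primary hydroxyl to (3S,4S)-4-Ar-3-hydroxyhex-5-enoic acid F2, and EDC coupling with N,O-dimethylhydroxylamine gives (3S,4S)-4-Ar-3-hydroxy-N-methoxy-N-methylhex-5-enamide F3. Treatment with the lateral anion of 20 (one extra equivalent to form the alkoxide) and then LiN(i-Pr)2 as in step 15 should give the open-chain 7-[(1R,2S)-2-Ar-1-hydroxybut-3-en-1-yl]-3-methylisoquinoline-6,8-diol F4. TIPSCl/imidazole then marks the C6 hydroxyl to give the 6-O-triisopropylsilyl ether F5, and Mitsunobu methylation gives the 8-O-methyl ether F6. PPTS in CH2Cl2 closes the secondary hydroxyl onto the dimethyl acetal, which returns the material to the route at 24.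

Step 10. The hindered gamma-aryl boronate may add slowly, so that the uncatalysed pathway or loss of facial control erodes enantio- and diastereoselectivity, or the acid catalyst may ionise the dimethyl acetal before the addition. Fallback: chromium-mediated (Nozaki–Hiyama–Kishi) allylation, which is anti-selective for gamma-substituted allyl halides and can be made enantioselective by a chiral ligand on chromium. Setting out from 7, Stille coupling with (E)-3-(tributylstannyl)prop-2-en-1-ol (Pd(PPh3)4, toluene) gives (E)-3-Ar-prop-2-en-1-ol F7. MsCl/Et3N followed by LiCl gives 1-[(E)-3-chloroprop-1-en-1-yl]-2-(dimethoxymethyl)-3-methoxy-5-(triisopropylsilyloxy)-4-[(triisopropylsilyloxy)methyl]benzene F8. CrCl2 with a chiral oxazoline–sulfonamide ligand and Et3N in THF, followed by aldehyde 12, should give 14, where the route is rejoined.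

Step 21. Palladium may be held by the ring nitrogen or by the ortho-hydroxy aldehyde so that turnover stops. The hindered alkene may be attacked at its terminal carbon (aldehyde formation), or a palladium hydride may move the double bond into conjugation with ring A and erase C4. Fallback: radical Markovnikov hydration followed by oxidation. Setting out from 27, Mukaiyama hydration (Co(acac)2, PhSiH3, O2, i-PrOH) should give the 1-hydroxyethyl analogue of 28 F9 as a mixture of carbinol epimers, and Dess–Martin periodinane (NaHCO3, CH2Cl2) oxidises it to the target 28.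

**Further compounds**

F1 | step 15 | (3S,4S)-4-Ar-hex-5-ene-1,3-diol | OCC[C@H](O)[C@@H](C=C)c1cc(O[Si](C(C)C)(C(C)C)C(C)C)c(CO[Si](C(C)C)(C(C)C)C(C)C)c(OC)c1C(OC)OC
F2 | step 15 | (3S,4S)-4-Ar-3-hydroxyhex-5-enoic acid | OC(=O)C[C@H](O)[C@@H](C=C)c1cc(O[Si](C(C)C)(C(C)C)C(C)C)c(CO[Si](C(C)C)(C(C)C)C(C)C)c(OC)c1C(OC)OC
F3 | step 15 | (3S,4S)-4-Ar-3-hydroxy-N-methoxy-N-methylhex-5-enamide | CON(C)C(=O)C[C@H](O)[C@@H](C=C)c1cc(O[Si](C(C)C)(C(C)C)C(C)C)c(CO[Si](C(C)C)(C(C)C)C(C)C)c(OC)c1C(OC)OC
F4 | step 15 | 7-[(1R,2S)-2-Ar-1-hydroxybut-3-en-1-yl]-3-methylisoquinoline-6,8-diol | Cc1cc2cc(O)c([C@H](O)[C@@H](C=C)c3cc(O[Si](C(C)C)(C(C)C)C(C)C)c(CO[Si](C(C)C)(C(C)C)C(C)C)c(OC)c3C(OC)OC)c(O)c2cn1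
F5 | step 15 | 7-[(1R,2S)-2-Ar-1-hydroxybut-3-en-1-yl]-3-methyl-6-(triisopropylsilyloxy)isoquinolin-8-ol | Cc1cc2cc(O[Si](C(C)C)(C(C)C)C(C)C)c([C@H](O)[C@@H](C=C)c3cc(O[Si](C(C)C)(C(C)C)C(C)C)c(CO[Si](C(C)C)(C(C)C)C(C)C)c(OC)c3C(OC)OC)c(O)c2cn1
F6 | step 15 | (1R,2S)-2-Ar-1-[8-methoxy-3-methyl-6-(triisopropylsilyloxy)isoquinolin-7-yl]but-3-en-1-ol | Cc1cc2cc(O[Si](C(C)C)(C(C)C)C(C)C)c([C@H](O)[C@@H](C=C)c3cc(O[Si](C(C)C)(C(C)C)C(C)C)c(CO[Si](C(C)C)(C(C)C)C(C)C)c(OC)c3C(OC)OC)c(OC)c2cn1
F7 | step 10 | (E)-3-Ar-prop-2-en-1-ol | COc1c(C(OC)OC)c(/C=C/CO)cc(O[Si](C(C)C)(C(C)C)C(C)C)c1CO[Si](C(C)C)(C(C)C)C(C)C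
F8 | step 10 | 1-[(E)-3-chloroprop-1-en-1-yl]-2-(dimethoxymethyl)-3-methoxy-5-(triisopropylsilyloxy)-4-[(triisopropylsilyloxy)methyl]benzene | COc1c(C(OC)OC)c(/C=C/CCl)cc(O[Si](C(C)C)(C(C)C)C(C)C)c1CO[Si](C(C)C)(C(C)C)C(C)C
F9 | step 21 | 1-hydroxyethyl analogue of 28 (both carbinol epimers) | COc1c(C=O)c(O)cc2c1[C@H]1Oc3cc4cc(C)ncc4c(OC)c3[C@H](O1)[C@H]2C(C)O
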